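**Plan**
- Retrosynthesis: the tricosyl chain is cut first at its C11–C12 CH2–CH2 bond (counted from ring C3), giving two primary alkyl halides, 1-bromododecane and 3-(11-iodoundecyl)-1H-pyrrole-2-carbaldehyde. The C3(ring)–C1(chain) bond is cut second, giving 3-bromo-1H-pyrrole-2-carbaldehyde and undec-10-yn-1-ol.
- Enabling feature: the bond lies in an unfunctionalised polymethylene chain, eleven carbons from pyrrole C3, and both of its carbons are primary. The only reactive sites, N1–H and the C2 formyl group, form a vinylogous formamide (N1–C2–CH=O) that is a poor electrophile. Two electrophilic CH2 carbons can therefore be united under Ni/Zn without a carbanion and without protecting groups.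
- Forward: the pyrrole ring is bought with the 2-CHO/3-Br pattern, which fixes the regiochemistry. The C11 arm is attached at C3 by Sonogashira coupling, saturated, and its OH turned into I. The chain is completed in the last step by reductive cross-electrophile coupling with the C12 bromide.
- Stereochemistry: the target has no stereocentre and no double-bond geometry, so nothing has to be controlled.

Key step: step 4

Assumption: 3-bromo-1H-pyrrole-2-carbaldehyde, undec-10-yn-1-ol and 1-bromododecane are taken as purchasable building blocks.

**Step 1**
Reactants: 1 3-bromo-1H-pyrrole-2-carbaldehyde; 2 undec-10-yn-1-ol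
Product: 3 3-(11-hydroxyundec-1-yn-1-yl)-1H-pyrrole-2-carbaldehyde
Conditions: PdCl2(PPh3)2 (5 mol%), CuI (10 mol%), Et3N, DMF, 70 °C, Ar
Reagents that add atoms: none
Why: Sonogashira coupling; the C3–Br bond is ortho to the formyl group and so activated for oxidative addition, and the amine base leaves the free OH, N–H and CHO untouched.

**Step 2**
Reactants: 3 3-(11-hydroxyundec-1-yn-1-yl)-1H-pyrrole-2-carbaldehyde
Product: 4 3-(11-hydroxyundecyl)-1H-pyrrole-2-carbaldehyde
Conditions: H2 (1 atm), 10% Pd/C, EtOAc, rt
Reagents that add atoms: none
Why: Heterogeneous catalytic hydrogenation should saturate the alkyne fully, while the pyrrole ring and its vinylogous-formamide aldehyde are not reduced at 1 atm, as in benzyl ester hydrogenolyses of formylpyrroles.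

**Step 3**
Reactants: 4 3-(11-hydroxyundecyl)-1H-pyrrole-2-carbaldehyde
Product: 5 3-(11-iodoundecyl)-1H-pyrrole-2-carbaldehyde
Conditions: PPh3, I2, imidazole, CH2Cl2, 0 °C to rt (Ph3P·I2 pre-formed, then 4 added)
Reagents that add atoms: iodine, II
Why: Appel-type iodination; iodide displaces the primary alkoxyphosphonium by SN2 under near-neutral conditions, so the aldehyde and N–H are not touched and the formyl-deactivated ring should not be iodinated.

**Step 4**
Reactants: 5 3-(11-iodoundecyl)-1H-pyrrole-2-carbaldehyde; 6 1-bromododecane (3 equiv)
Product: 7 3-tricosyl-1H-pyrrole-2-carbaldehyde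
Conditions: Ni(cod)2 (10 mol%), pybox ligand (12 mol%), Zn dust (3 equiv), DMA, 25 °C, Ar
Reagents that add atoms: none
Why: Low-valent pybox–nickel should take the halogen atom from the C–I bond of 5 and the C–Br bond of 6 to give two primary alkyl radicals; one is held as alkyl–Ni(II), reduced by zinc to alkyl–Ni(I), which captures the second radical to give a dialkyl–Ni(III) species, and reductive elimination forms the CH2–CH2 bond while zinc returns the catalyst. The closest known reaction type is the Ni/pybox-catalysed, zinc-mediated reductive cross-coupling of two unactivated alkyl halides, a union of two electrophilic sp3 carbons. No ring is closed and no stereocentre is formed. The step needs cross- over homo-coupling, which rests on the threefold excess of the cheap bromide 6 and on the iodide/bromide pairing, and the two homodimers (tetracosane and the C22 bis-pyrrole dialdehyde) differ strongly in polarity from 7, so they should separate by chromatography. It also needs reaction at carbon–halogen in preference to CHO and N–H, which is secured by the vinylogous-formamide character of the N1–C2–CH=O unit (low electrophilicity, hard to reduce) and by the base-free, hydride-free medium, in which the acidic N–H cannot be alkylated by the primary iodide. Because no dodecyl carbanion is used, the unprotected formylpyrrole can be carried into the last step and the target is formed directly.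

**Compound list**
1 | 3-bromo-1H-pyrrole-2-carbaldehyde | O=Cc1[nH]ccc1Br | starting material
2 | undec-10-yn-1-ol | C#CCCCCCCCCCO | starting material
3 | 3-(11-hydroxyundec-1-yn-1-yl)-1H-pyrrole-2-carbaldehyde | O=Cc1[nH]ccc1C#CCCCCCCCCCO | intermediate
4 | 3-(11-hydroxyundecyl)-1H-pyrrole-2-carbaldehyde | O=Cc1[nH]ccc1CCCCCCCCCCCO | intermediate
5 | 3-(11-iodoundecyl)-1H-pyrrole-2-carbaldehyde | O=Cc1[nH]ccc1CCCCCCCCCCCI | intermediate
6 | 1-bromododecane | CCCCCCCCCCCCBr | starting material
7 | 3-tricosyl-1H-pyrrole-2-carbaldehyde | CCCCCCCCCCCCCCCCCCCCCCCc1cc[nH]c1C=O | target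

Total step count: 4. Longest linear sequence: 4 steps (1 → 3 → 4 → 5 → 7).

**Steps most likely to fail**

Step 4. Homo-coupling of each halide may outrun the cross-coupling. The C–I bond may also be reduced through an alkylzinc that is quenched by the N–H, or the alkyl radical or alkylnickel may add to the formyl group. The fallback makes the same CH2–CH2 bond by a polar copper-catalysed coupling before the heterocycle is attached, and sets out from 2. Tosylation (TsCl, pyridine, CH2Cl2, 0 °C) would give undec-10-yn-1-yl 4-methylbenzenesulfonate F1. Dodecylmagnesium bromide (2.5 equiv; the first equivalent is held on the acetylenic carbon and returned on work-up) with catalytic Li2CuCl4 in THF, −20 °C to rt, would give tricos-1-yne F2. Sonogashira coupling of F2 with 1 under the conditions of step 1 would give 3-(tricos-1-yn-1-yl)-1H-pyrrole-2-carbaldehyde F3. Hydrogenation as in step 2 would bring the route back at 7.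

Step 1. Oxidative addition into the electron-rich N–H bromopyrrole may be slow, so that copper-mediated oxidative dimerisation of the alkyne takes over. The fallback attaches the saturated arm directly by a B-alkyl Suzuki–Miyaura coupling and sets out from 1. Undec-10-en-1-ol with 9-BBN-H (2.1 equiv, THF, rt; the first equivalent caps the hydroxyl with loss of H2) would give 9-[11-(9-borabicyclo[3.3.1]nonan-9-yloxy)undecyl]-9-borabicyclo[3.3.1]nonane F4. Coupling of F4 with 1 (PdCl2(dppf), aq. K3PO4, DMF/THF, 60 °C) and aqueous work-up would bring the route back at 4, so that 3 and step 2 are bypassed.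

Step 3. The ring may be iodinated by free iodine, or the pyrrole N–H may be alkylated by the new primary iodide while imidazole is present. The fallback avoids elemental iodine and phosphonium activation and sets out from 4. MsCl, Et3N, CH2Cl2, 0 °C would give 11-(2-formyl-1H-pyrrol-3-yl)undecyl methanesulfonate F5. Finkelstein displacement (NaI, acetone, reflux) would bring the route back at 5.

**Further compounds**
F1 | step 4 | undec-10-yn-1-yl 4-methylbenzenesulfonate | C#CCCCCCCCCCOS(=O)(=O)c1ccc(C)cc1
F2 | step 4 | tricos-1-yne | C#CCCCCCCCCCCCCCCCCCCCCC
F3 | step 4 | 3-(tricos-1-yn-1-yl)-1H-pyrrole-2-carbaldehyde | O=Cc1[nH]ccc1C#CCCCCCCCCCCCCCCCCCCCCC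
F4 | step 1 | 9-[11-(9-borabicyclo[3.3.1]nonan-9-yloxy)undecyl]-9-borabicyclo[3.3.1]nonane | B1(CCCCCCCCCCCOB2C3CCCC2CCC3)C2CCCC1CCC2
F5 | step 3 | 11-(2-formyl-1H-pyrrol-3-yl)undecyl methanesulfonate | O=Cc1[nH]ccc1CCCCCCCCCCCOS(C)(=O)=O
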